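Atoms are counted from the lactone carbonyl (C1) to the chain methyl (C26). The 5,6-dihydropyran-2-one (ring A: O, C1–C5) is disconnected at C1: because this carbon lies between the ring oxygen on C5 and the cis C2=C3 alkene, it can be brought in as carbon monoxide, and one palladium-catalysed carbonylative lactonisation forms C1–C2 and C1–O and closes ring A. The precursor is the (Z)-C2 iodoalkene with its only free hydroxyl on C5, C7 as a TBS ether and C9/C11 as an acetonide. C9 and C11 are bought with the statin side-chain aldehyde (C7–C12); Wittig olefination and hydrogenation add the tail, and reagent-controlled allyl- and allenylboration set C7 and C5.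

Key step: step 10

Remark: 1 is assumed to be purchased as such (a bulk statin intermediate). CIP descriptors at C7 and C9 change between intermediates only because substituent priorities change; the all-syn arrangement of the four oxygens is the same throughout.

**Step 1**
Reactants: 1 statin side-chain aldehyde (C7–C12, acetonide on the C9/C11 oxygens, tert-butyl ester at C7); 2 tetradecyl(triphenyl)phosphonium bromide
Product: 4 tert-butyl 2-[(4R,6S)-2,2-dimethyl-6-[(1Z)-pentadec-1-en-1-yl]-1,3-dioxan-4-yl]acetate, via triphenyl(tetradecylidene)phosphorane 3 (not isolated)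
Conditions: 2, NaN(SiMe3)2, THF, 0 °C; then 1, −78 °C → rt
Reagents that add atoms: none
Why: Wittig olefination with a non-stabilised ylide at −78 °C should outrun enolisation of the α-alkoxy aldehyde, so C11 keeps its configuration, and the alkene geometry is irrelevant because step 2 saturates it.

**Step 2**
Reactants: 4 (Z)-alkene ester
Product: 5 tert-butyl 2-[(4R,6R)-2,2-dimethyl-6-pentadecyl-1,3-dioxan-4-yl]acetate
Conditions: H2 (1 atm), Pd/C (10 %), EtOAc, rt
Reagents that add atoms: none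
Why: Heterogeneous catalytic hydrogenation saturates the C12=C13 alkene while the acetonide and the tert-butyl ester are inert, and no stereocentre is formed or touched.

**Step 3**
Reactants: 5 saturated ester
Product: 6 2-[(4R,6R)-2,2-dimethyl-6-pentadecyl-1,3-dioxan-4-yl]acetaldehyde (C7 aldehyde)
Conditions: i-Bu2AlH (1.1 equiv), CH2Cl2, −78 °C; aq. KNaC4H4O6 work-up
Reagents that add atoms: none
Why: Partial ester reduction with i-Bu2AlH should stop at the aldehyde because the aluminium hemiacetal, stabilised by the bulky tert-butoxy group and by chelation to the C9 ring oxygen, persists at −78 °C until the quench.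

**Step 4**
Reactants: 6 C7 aldehyde; 7 allylmagnesium bromide
Product: 9 (2S)-1-[(4S,6R)-2,2-dimethyl-6-pentadecyl-1,3-dioxan-4-yl]pent-4-en-2-ol, via B-allylbis(isopinocampheyl)borane 8 (not isolated)
Conditions: (−)-Ipc2BOMe [(+)-α-pinene series], 7, Et2O, 0 °C → rt; then 6, −78 °C; NaOH (aq.), H2O2, 0 °C → rt
Reagents that add atoms: none
Why: Brown allylboration through a chair Zimmerman–Traxler transition state is reagent-controlled, and borane 8 delivers the allyl group to the Si face of the aldehyde, which sets C7 syn to the C9 oxygen regardless of the weak bias of the β-alkoxy group.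

**Step 5**
Reactants: 9 homoallylic alcohol
Product: 10 tert-butyl{[(2S)-1-[(4R,6R)-2,2-dimethyl-6-pentadecyl-1,3-dioxan-4-yl]pent-4-en-2-yl]oxy}dimethylsilane (C7 TBS ether)
Conditions: TBSCl, imidazole, DMF, rt → 40 °C
Reagents that add atoms: tert-butyldimethylsilyl chloride, CC(C)(C)[Si](C)(C)Cl
Why: Imidazole-promoted O-silylation of the secondary alcohol blocks the C7 hydroxyl, so that the C5 hydroxyl made later is the only free one.

**Step 6**
Reactants: 10 C7 TBS ether
Product: 12 (3R)-3-[(tert-butyldimethylsilyl)oxy]-4-[(4R,6R)-2,2-dimethyl-6-pentadecyl-1,3-dioxan-4-yl]butanal, via secondary ozonide 11 (not isolated)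
Conditions: O3, CH2Cl2, −78 °C; then PPh3, −78 °C → rt
Reagents that add atoms: ozone, [O-][O+]=O
Why: Ozonolysis of the terminal alkene with reductive cleavage of the ozonide by PPh3 gives the C5 aldehyde without touching the silyl ether, the acetonide or the C7 stereocentre.

**Step 7**
Reactants: 12 C5 aldehyde; 13 allenylboronic acid pinacol ester
Product: 14 (4S,6S)-6-[(tert-butyldimethylsilyl)oxy]-7-[(4R,6R)-2,2-dimethyl-6-pentadecyl-1,3-dioxan-4-yl]hept-1-yn-4-ol
Conditions: 13 (1.5 equiv), (S)-TRIP [(S)-3,3′-bis(2,4,6-triisopropylphenyl)-1,1′-binaphthyl-2,2′-diyl hydrogen phosphate] (10 mol %), 4 Å MS, toluene, −20 °C; aq. NaHCO3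
Reagents that add atoms: none
Why: Chiral phosphoric acid-catalysed allenylboration (SE2′ addition through a six-membered chair in which the acid bridges a boronate oxygen and the formyl hydrogen) gives the homopropargylic alcohol, the (S)-catalyst being the enantiomer expected to direct attack to the Si face so that C5 forms syn to the C7 silyl ether under catalyst control.

**Step 8**
Reactants: 14 homopropargylic alcohol
Product: 15 (4S,6S)-6-[(tert-butyldimethylsilyl)oxy]-7-[(4R,6R)-2,2-dimethyl-6-pentadecyl-1,3-dioxan-4-yl]-1-iodohept-1-yn-4-ol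
Conditions: NIS, AgNO3 (10 mol %), acetone, rt, dark
Reagents that add atoms: N-iodosuccinimide, O=C1CCC(=O)N1I
Why: Silver-catalysed electrophilic iodination of the terminal alkyne (through the silver acetylide) is selective for the acetylenic C–H bond and tolerates the free secondary alcohol, the silyl ether and the acetonide.

**Step 9**
Reactants: 15 iodoalkyne
Product: 16 (1Z,4S,6S)-6-[(tert-butyldimethylsilyl)oxy]-7-[(4R,6R)-2,2-dimethyl-6-pentadecyl-1,3-dioxan-4-yl]-1-iodohept-1-en-4-ol
Conditions: 2-nitrobenzenesulfonyl hydrazide (NBSH), Et3N, THF/i-PrOH, rt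
Reagents that add atoms: none
Why: Diimide reduction transfers two hydrogens suprafacially to the iodoalkyne, so the (Z)-iodoalkene should form without hydrogenolysis of the C–I bond and without acid or base stress on the protecting groups.

**Step 10**
Reactants: 16 (Z)-iodoalkenol; 17 carbon monoxide
Product: 18 (6S)-6-{(2R)-2-[(tert-butyldimethylsilyl)oxy]-3-[(4R,6R)-2,2-dimethyl-6-pentadecyl-1,3-dioxan-4-yl]propyl}-5,6-dihydro-2H-pyran-2-one
Conditions: 17 (1 atm, balloon), Pd(PPh3)4 (5 mol %), Et3N (2 equiv), THF/MeCN, 50 °C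
Reagents that add atoms: none
Why: Zerovalent palladium adds oxidatively to the C2–I bond with retention of the Z geometry, CO inserts to give an acyl complex of divalent palladium, and the C5 hydroxyl captures the acyl carbon (directly, or by C–O reductive elimination from the acyl(alkoxo)palladium chelate) while Et3N takes up HI and zerovalent palladium is regenerated. The closest known reaction type is the palladium-catalysed intramolecular alkoxycarbonylation of (Z)-iodoalkenols to butenolides and 5,6-dihydropyran-2-ones. Ring A closes in a 6-exo-trig mode at the acyl carbon, the cis C2=C3 bond holding the acyl group and the C5 hydroxyl within bonding distance. No stereocentre is created, and C5 is not at risk because its C–O bond is never broken. The step needs retention of alkene geometry, which stereospecific oxidative addition supplies, and selectivity for one hydroxyl, which the substrate secures because C7 is silylated and the C9/C11 oxygens are tied up in the acetonide.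

**Step 11**
Reactants: 18 protected lactone
Product: 19 (6S)-6-[(2R,4R,6R)-2,4,6-trihydroxyhenicosyl]-5,6-dihydro-2H-pyran-2-one (target)
Conditions: HF (48 % aq.), MeCN/CH2Cl2, 0 °C → rt
Reagents that add atoms: none
Why: Acidic global deprotection with aqueous HF should cleave the TBS ether and hydrolyse the acetonide in one operation, a non-basic medium being chosen so that the freed C7 hydroxyl is not driven into oxa-Michael addition to C3 and the lactone is not opened.

**Compound list**

1 | tert-butyl 2-[(4R,6S)-6-formyl-2,2-dimethyl-1,3-dioxan-4-yl]acetate | O=C[C@@H]1C[C@@H](OC(C)(C)O1)CC(=O)OC(C)(C)C | starting material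
2 | tetradecyl(triphenyl)phosphonium bromide | CCCCCCCCCCCCCC[P+](c1ccccc1)(c1ccccc1)c1ccccc1.[Br-] | starting material
3 | triphenyl(tetradecylidene)phosphorane | CCCCCCCCCCCCCC=P(c1ccccc1)(c1ccccc1)c1ccccc1 | intermediate
4 | tert-butyl 2-[(4R,6S)-2,2-dimethyl-6-[(1Z)-pentadec-1-en-1-yl]-1,3-dioxan-4-yl]acetate | CCCCCCCCCCCCC/C=C\[C@@H]1C[C@@H](OC(C)(C)O1)CC(=O)OC(C)(C)C | intermediate
5 | tert-butyl 2-[(4R,6R)-2,2-dimethyl-6-pentadecyl-1,3-dioxan-4-yl]acetate | CCCCCCCCCCCCCCC[C@@H]1C[C@@H](OC(C)(C)O1)CC(=O)OC(C)(C)C | intermediate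
6 | 2-[(4R,6R)-2,2-dimethyl-6-pentadecyl-1,3-dioxan-4-yl]acetaldehyde | CCCCCCCCCCCCCCC[C@@H]1C[C@@H](OC(C)(C)O1)CC=O | intermediate
7 | allylmagnesium bromide | C=CC[Mg]Br | starting material
8 | B-allylbis(isopinocampheyl)borane, both isopinocampheyl groups (1R,2S,3R,5R), from (+)-α-pinene | C=CCB([C@@H]1C[C@@H]2C[C@H]([C@H]1C)C2(C)C)[C@@H]1C[C@@H]2C[C@H]([C@H]1C)C2(C)C | intermediate
9 | (2S)-1-[(4S,6R)-2,2-dimethyl-6-pentadecyl-1,3-dioxan-4-yl]pent-4-en-2-ol | CCCCCCCCCCCCCCC[C@@H]1C[C@@H](OC(C)(C)O1)C[C@@H](O)CC=C | intermediate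
10 | tert-butyl{[(2S)-1-[(4R,6R)-2,2-dimethyl-6-pentadecyl-1,3-dioxan-4-yl]pent-4-en-2-yl]oxy}dimethylsilane | CCCCCCCCCCCCCCC[C@@H]1C[C@@H](OC(C)(C)O1)C[C@@H](O[Si](C)(C)C(C)(C)C)CC=C | intermediate
11 | 3-{(2R)-2-[(tert-butyldimethylsilyl)oxy]-3-[(4R,6R)-2,2-dimethyl-6-pentadecyl-1,3-dioxan-4-yl]propyl}-1,2,4-trioxolane (secondary ozonide, both epimers at the trioxolane carbon) | CCCCCCCCCCCCCCC[C@@H]1C[C@@H](OC(C)(C)O1)C[C@@H](O[Si](C)(C)C(C)(C)C)CC1OCOO1 | intermediate
12 | (3R)-3-[(tert-butyldimethylsilyl)oxy]-4-[(4R,6R)-2,2-dimethyl-6-pentadecyl-1,3-dioxan-4-yl]butanal | CCCCCCCCCCCCCCC[C@@H]1C[C@@H](OC(C)(C)O1)C[C@@H](O[Si](C)(C)C(C)(C)C)CC=O | intermediate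
13 | 4,4,5,5-tetramethyl-2-(propa-1,2-dien-1-yl)-1,3,2-dioxaborolane (allenylboronic acid pinacol ester) | C=C=CB1OC(C)(C)C(C)(C)O1 | starting material
14 | (4S,6S)-6-[(tert-butyldimethylsilyl)oxy]-7-[(4R,6R)-2,2-dimethyl-6-pentadecyl-1,3-dioxan-4-yl]hept-1-yn-4-ol | CCCCCCCCCCCCCCC[C@@H]1C[C@@H](OC(C)(C)O1)C[C@@H](O[Si](C)(C)C(C)(C)C)C[C@@H](O)CC#C | intermediate
15 | (4S,6S)-6-[(tert-butyldimethylsilyl)oxy]-7-[(4R,6R)-2,2-dimethyl-6-pentadecyl-1,3-dioxan-4-yl]-1-iodohept-1-yn-4-ol | CCCCCCCCCCCCCCC[C@@H]1C[C@@H](OC(C)(C)O1)C[C@@H](O[Si](C)(C)C(C)(C)C)C[C@@H](O)CC#CI | intermediate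
16 | (1Z,4S,6S)-6-[(tert-butyldimethylsilyl)oxy]-7-[(4R,6R)-2,2-dimethyl-6-pentadecyl-1,3-dioxan-4-yl]-1-iodohept-1-en-4-ol | CCCCCCCCCCCCCCC[C@@H]1C[C@@H](OC(C)(C)O1)C[C@@H](O[Si](C)(C)C(C)(C)C)C[C@@H](O)C/C=C\I | intermediate
17 | carbon monoxide | [C-]#[O+] | starting material
18 | (6S)-6-{(2R)-2-[(tert-butyldimethylsilyl)oxy]-3-[(4R,6R)-2,2-dimethyl-6-pentadecyl-1,3-dioxan-4-yl]propyl}-5,6-dihydro-2H-pyran-2-one | CCCCCCCCCCCCCCC[C@@H]1C[C@@H](OC(C)(C)O1)C[C@@H](O[Si](C)(C)C(C)(C)C)C[C@@H]1CC=CC(=O)O1 | intermediate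
19 | (6S)-6-[(2R,4R,6R)-2,4,6-trihydroxyhenicosyl]-5,6-dihydro-2H-pyran-2-one | CCCCCCCCCCCCCCC[C@@H](O)C[C@@H](O)C[C@@H](O)C[C@@H]1CC=CC(=O)O1 | target

Total step count: 11. Longest linear sequence: 11 steps (1 → 19).

**Steps most likely to fail**

Step 7. The catalyst may fail to override the resident C7 centre, giving poor facial selectivity at C5, or turnover may stall with the hindered aliphatic aldehyde. The fallback sets out from 12 and returns at 16, bypassing 14 and 15. Brown allylboration of 12 with borane 8 (Et2O, −78 °C; NaOH, H2O2) should give the homoallylic alcohol F1 with the same Si-face preference as in step 4. Silylation (TESCl, imidazole, CH2Cl2) gives the C5 triethylsilyl ether F2. Ozonolysis (O3, CH2Cl2, −78 °C; PPh3) passes through the ozonide F3 to the aldehyde F4. Stork–Zhao olefination ((iodomethyl)triphenylphosphonium iodide, NaN(SiMe3)2, THF/DMPU, −78 °C) gives the (Z)-iodoalkene F5. HF·pyridine buffered with pyridine (THF, 0 °C) then removes the triethylsilyl group selectively, leaving the TBS ether and the acetonide, and delivers 16.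

Step 10. Carbonyl insertion may be slow or the catalyst may decompose, so that hydrodeiodination or recovered iodide takes the place of ring closure. The fallback sets out from 14 and returns at 18. Double deprotonation of 14 (n-BuLi, 2.2 equiv, THF, −78 °C), carboxylation with CO2 and mild acidification (aq. NaH2PO4) give the hydroxy ynoic acid F6. Lindlar semi-hydrogenation (H2, Pd/CaCO3 poisoned with Pb(OAc)2, quinoline, EtOAc) gives the (Z)-hydroxy enoic acid F7, which should lactonise with a trace of PPTS in toluene (rt → 40 °C) to 18.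

Step 11. Under acid the liberated C7 hydroxyl may add in conjugate fashion to C3, or the acetonide may hydrolyse incompletely, giving mixtures. The fallback sets out from 18 and returns at 19, unmasking in two stages so that the C7 hydroxyl is freed last and under buffered conditions. Transketalisation (PPTS, MeOH, rt) removes only the acetonide and gives the C7-silylated diol F8, in which no hydroxyl can reach C3 through a six-membered ring. HF·pyridine buffered with pyridine (THF, 0 °C → rt) then cleaves the TBS ether to give 19.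

**Further compounds**

F1 | step 7 | (4S,6S)-6-[(tert-butyldimethylsilyl)oxy]-7-[(4R,6R)-2,2-dimethyl-6-pentadecyl-1,3-dioxan-4-yl]hept-1-en-4-ol | CCCCCCCCCCCCCCC[C@@H]1C[C@@H](OC(C)(C)O1)C[C@@H](O[Si](C)(C)C(C)(C)C)C[C@@H](O)CC=C
F2 | step 7 | (4S,6R)-6-[(tert-butyldimethylsilyl)oxy]-7-[(4R,6R)-2,2-dimethyl-6-pentadecyl-1,3-dioxan-4-yl]-4-[(triethylsilyl)oxy]hept-1-ene | CCCCCCCCCCCCCCC[C@@H]1C[C@@H](OC(C)(C)O1)C[C@@H](O[Si](C)(C)C(C)(C)C)C[C@@H](O[Si](CC)(CC)CC)CC=C
F3 | step 7 | secondary ozonide of F2 (3-substituted 1,2,4-trioxolane, both epimers at the trioxolane carbon) | CCCCCCCCCCCCCCC[C@@H]1C[C@@H](OC(C)(C)O1)C[C@@H](O[Si](C)(C)C(C)(C)C)C[C@@H](O[Si](CC)(CC)CC)CC1OCOO1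
F4 | step 7 | (3R,5R)-5-[(tert-butyldimethylsilyl)oxy]-6-[(4R,6R)-2,2-dimethyl-6-pentadecyl-1,3-dioxan-4-yl]-3-[(triethylsilyl)oxy]hexanal | CCCCCCCCCCCCCCC[C@@H]1C[C@@H](OC(C)(C)O1)C[C@@H](O[Si](C)(C)C(C)(C)C)C[C@@H](O[Si](CC)(CC)CC)CC=O
F5 | step 7 | (1Z,4S,6R)-6-[(tert-butyldimethylsilyl)oxy]-7-[(4R,6R)-2,2-dimethyl-6-pentadecyl-1,3-dioxan-4-yl]-1-iodo-4-[(triethylsilyl)oxy]hept-1-ene | CCCCCCCCCCCCCCC[C@@H]1C[C@@H](OC(C)(C)O1)C[C@@H](O[Si](C)(C)C(C)(C)C)C[C@@H](O[Si](CC)(CC)CC)C/C=C\I
F6 | step 10 | (5S,7S)-7-[(tert-butyldimethylsilyl)oxy]-8-[(4R,6R)-2,2-dimethyl-6-pentadecyl-1,3-dioxan-4-yl]-5-hydroxyoct-2-ynoic acid | CCCCCCCCCCCCCCC[C@@H]1C[C@@H](OC(C)(C)O1)C[C@@H](O[Si](C)(C)C(C)(C)C)C[C@@H](O)CC#CC(=O)O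
F7 | step 10 | (2Z,5S,7S)-7-[(tert-butyldimethylsilyl)oxy]-8-[(4R,6R)-2,2-dimethyl-6-pentadecyl-1,3-dioxan-4-yl]-5-hydroxyoct-2-enoic acid | CCCCCCCCCCCCCCC[C@@H]1C[C@@H](OC(C)(C)O1)C[C@@H](O[Si](C)(C)C(C)(C)C)C[C@@H](O)C/C=C\C(=O)O
F8 | step 11 | (6S)-6-{(2R,4R,6R)-2-[(tert-butyldimethylsilyl)oxy]-4,6-dihydroxyhenicosyl}-5,6-dihydro-2H-pyran-2-one | CCCCCCCCCCCCCCC[C@@H](O)C[C@@H](O)C[C@@H](O[Si](C)(C)C(C)(C)C)C[C@@H]1CC=CC(=O)O1
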